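**Retrosynthetic overview**

- The strategy rests on ring A: the depside ester carbon on C1, OH on C2, OMe on C4, unsubstituted C3 and C5, and the 2-oxononyl chain on C6. A 1,1,3-trioxygenated butadiene delivers exactly this 2-hydroxy-4-methoxy pattern to an alk-2-ynoate.
- Key disconnection: the C1–C2 and C5–C6 bonds of ring A, by Diels–Alder reaction of a ring B aryl ynoate with 1,3-dimethoxy-1-(trimethylsilyloxy)buta-1,3-diene and eliminative aromatisation. Ring B is bought as orsellinic acid, so ring A is the only ring formed.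
- The depside C–O bond is made before ring A exists, between a 4-substituted but-2-ynoic acid and the free 4-OH of benzyl orsellinate. The ynoic acid comes from octanal dithiane (the side-chain ketone masked as a 1,3-dithiane) by propargylation and carboxylation.
- Endgame: non-oxidative dithiane hydrolysis, then hydrogenolysis of the benzyl ester.

Key step: step 7

Remark: the chelated 2-OH of ring B is carried free rather than as a benzyl ether (it cannot be benzylated selectively in few steps and is a poor nucleophile), so the key-step precursor 11 and product 17 bear OH at that position; the target has no stereocentre.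

**Step 1**
Reactants: 1 octanal
Product: 2 2-heptyl-1,3-dithiane
Conditions: propane-1,3-dithiol, BF3·OEt2, CH2Cl2, 0 °C → rt
Reagents that add atoms: propane-1,3-dithiol, SCCCS
Why: Lewis-acid-promoted dithioacetalisation of an unhindered aldehyde (Corey–Seebach dithiane formation) is reliable and creates no stereocentre.

**Step 2**
Reactants: 2 2-heptyl-1,3-dithiane; 3 3-bromoprop-1-yne
Product: 5 2-heptyl-2-(prop-2-yn-1-yl)-1,3-dithiane, via lithiated dithiane 4 (not isolated)
Conditions: n-BuLi, THF, −30 °C; then 3, −78 °C → rt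
Reagents that add atoms: none
Why: Corey–Seebach umpolung alkylation, in which the soft 2-lithiodithiane should displace the propargylic bromide by SN2 at −78 °C faster than it abstracts the acetylenic proton; no stereocentre is formed.

**Step 3**
Reactants: 5 2-heptyl-2-(prop-2-yn-1-yl)-1,3-dithiane
Product: 8 4-(2-heptyl-1,3-dithian-2-yl)but-2-ynoic acid, via lithium acetylide 6 (not isolated), via lithium ynoate 7 (not isolated)
Conditions: n-BuLi, THF, −78 °C; CO2 (gas), −78 → 0 °C; 1 M HCl work-up
Reagents that add atoms: carbon dioxide, O=C=O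
Why: Deprotonation of the terminal alkyne and carboxylation of the lithium acetylide is the standard route to alk-2-ynoic acids, and the fully substituted dithiane carbon carries no competing acidic hydrogen.

**Step 4**
Reactants: 9 orsellinic acid (2,4-dihydroxy-6-methylbenzoic acid)
Product: 10 benzyl 2,4-dihydroxy-6-methylbenzoate
Conditions: BnBr, KHCO3, DMF, rt
Reagents that add atoms: benzyl bromide, BrCc1ccccc1
Why: Carboxylate O-alkylation (SN2), since KHCO3 ionises only the carboxylic acid so both phenols stay free, and room temperature avoids decarboxylation of orsellinic acid.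

**Step 5**
Reactants: 8 4-(2-heptyl-1,3-dithian-2-yl)but-2-ynoic acid; 10 benzyl 2,4-dihydroxy-6-methylbenzoate
Product: 11 benzyl 4-{[4-(2-heptyl-1,3-dithian-2-yl)but-2-ynoyl]oxy}-2-hydroxy-6-methylbenzoate
Conditions: DCC, DMAP (5 mol%), CH2Cl2, −20 → 0 °C
Reagents that add atoms: none
Why: Steglich esterification, selective for the 4-OH because the 2-OH is hydrogen-bonded to and flanked by the benzyl ester carbonyl, and unhindered because the acyl carbon sits on an sp carbon; no stereocentre.

**Step 6**
Reactants: 12 methyl (E)-3-methoxybut-2-enoate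
Product: 14 1,3-dimethoxy-1-(trimethylsilyloxy)buta-1,3-diene, via lithium dienolate 13 (not isolated)
Conditions: LiN(i-Pr)2, THF, −78 °C; Me3SiCl, −78 °C → rt; used directly after filtration and concentration under argon
Reagents that add atoms: chlorotrimethylsilane, C[Si](C)(C)Cl
Why: γ-Deprotonation of the vinylogous carbonate gives the extended dienolate, which is O-silylated to the silyl ketene acetal diene (standard preparation of this diene).

**Step 7**
Reactants: 11 benzyl 4-{[4-(2-heptyl-1,3-dithian-2-yl)but-2-ynoyl]oxy}-2-hydroxy-6-methylbenzoate; 14 1,3-dimethoxy-1-(trimethylsilyloxy)buta-1,3-diene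
Product: 17 benzyl 4-({2-[(2-heptyl-1,3-dithian-2-yl)methyl]-6-hydroxy-4-methoxybenzoyl}oxy)-2-hydroxy-6-methylbenzoate, via cyclohexadiene cycloadduct 15 (not isolated), via cyclohexadienone 16 (not isolated)
Conditions: 14 (3 equiv, in two portions), PhMe, 110 °C, sealed tube; then 0.1 M HCl, THF, 0 °C
Reagents that add atoms: none
Why: This is a normal-electron-demand Diels–Alder reaction of a silyl ketene acetal diene with an alkynoate, the known route from 1,1,3-trioxygenated butadienes to resorcylate esters; it is concerted but asynchronous, the unsubstituted CH2 terminus of 14 bonding first to the ynoate β-carbon and the ketene acetal carbon then to the α-carbon. Ring A is closed by this [4+2] cycloaddition, which forms the C5–C6 and C1–C2 bonds and gives the cyclohexa-1,4-diene 15; its mixed acetal carbon expels methoxytrimethylsilane to give dienone 16, which tautomerises irreversibly to the phenol. No stereocentre remains in 17, because the only stereogenic atom formed (the acetal carbon of racemic 15) is lost on aromatisation. The selectivity needed is regiochemical and is secured by the matched polarisation of the partners, which places the hydroxyl on C2 beside the ester carbon and the methoxy group on C4 para to it. The aryl ester lowers the alkyne LUMO relative to an alkyl ester, the dithiane and benzyl ester are thermally inert, and the excess of 14 covers any silyl transfer to the chelated ring B phenol, which the acidic work-up reverses.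

**Step 8**
Reactants: 17 benzyl 4-({2-[(2-heptyl-1,3-dithian-2-yl)methyl]-6-hydroxy-4-methoxybenzoyl}oxy)-2-hydroxy-6-methylbenzoate
Product: 18 benzyl 2-hydroxy-4-{[2-hydroxy-4-methoxy-6-(2-oxononyl)benzoyl]oxy}-6-methylbenzoate
Conditions: MeI (excess), CaCO3, MeCN/H2O (9:1), 40 °C
Reagents that add atoms: water, O
Why: Alkylative dithiane hydrolysis (S-methylation, ring opening to a thionium ion, capture by water) is buffered and non-oxidising, chosen because halonium or hypervalent-iodine reagents would attack the electron-rich phenolic ring A, while CaCO3 is too weak a base to O-methylate the two chelated phenols.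

**Step 9**
Reactants: 18 benzyl 2-hydroxy-4-{[2-hydroxy-4-methoxy-6-(2-oxononyl)benzoyl]oxy}-6-methylbenzoate
Product: 19 2-hydroxy-4-{[2-hydroxy-4-methoxy-6-(2-oxononyl)benzoyl]oxy}-6-methylbenzoic acid (target)
Conditions: H2 (1 atm), Pd/C (10% palladium on carbon), EtOAc, rt
Reagents that add atoms: none
Why: Catalytic hydrogenolysis of the benzyl ester C–O bond should leave the aryl ester, the dialkyl ketone and the phenols untouched under 1 atm of hydrogen in a neutral solvent once 18 has been freed of sulfur by-products by chromatography.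

**Compound list**

1 | octanal | CCCCCCCC=O | starting material
2 | 2-heptyl-1,3-dithiane | CCCCCCCC1SCCCS1 | intermediate
3 | 3-bromoprop-1-yne | C#CCBr | starting material
4 | 2-heptyl-2-lithio-1,3-dithiane | CCCCCCCC1([Li])SCCCS1 | intermediate (not isolated)
5 | 2-heptyl-2-(prop-2-yn-1-yl)-1,3-dithiane | CCCCCCCC1(CC#C)SCCCS1 | intermediate
6 | [3-(2-heptyl-1,3-dithian-2-yl)prop-1-yn-1-yl]lithium | CCCCCCCC1(CC#C[Li])SCCCS1 | intermediate (not isolated)
7 | lithium 4-(2-heptyl-1,3-dithian-2-yl)but-2-ynoate | CCCCCCCC1(CC#CC(=O)[O-])SCCCS1.[Li+] | intermediate (not isolated)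
8 | 4-(2-heptyl-1,3-dithian-2-yl)but-2-ynoic acid | CCCCCCCC1(SCCCS1)CC#CC(=O)O | intermediate
9 | orsellinic acid (2,4-dihydroxy-6-methylbenzoic acid) | Cc1cc(O)cc(O)c1C(=O)O | starting material
10 | benzyl 2,4-dihydroxy-6-methylbenzoate | Cc1cc(O)cc(O)c1C(=O)OCc1ccccc1 | intermediate
11 | benzyl 4-{[4-(2-heptyl-1,3-dithian-2-yl)but-2-ynoyl]oxy}-2-hydroxy-6-methylbenzoate | CCCCCCCC1(SCCCS1)CC#CC(=O)Oc1cc(C)c(C(=O)OCc2ccccc2)c(O)c1 | intermediate
12 | methyl (E)-3-methoxybut-2-enoate | CO/C(C)=C/C(=O)OC | starting material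
13 | lithium 1,3-dimethoxybuta-1,3-dien-1-olate | C=C(OC)C=C(OC)[O-].[Li+] | intermediate (not isolated)
14 | 1,3-dimethoxy-1-(trimethylsilyloxy)buta-1,3-diene | C=C(OC)C=C(OC)O[Si](C)(C)C | intermediate
15 | benzyl 4-({2-[(2-heptyl-1,3-dithian-2-yl)methyl]-4,6-dimethoxy-6-(trimethylsilyloxy)cyclohexa-1,4-diene-1-carbonyl}oxy)-2-hydroxy-6-methylbenzoate (racemic at the acetal carbon) | CCCCCCCC1(SCCCS1)CC1=C(C(=O)Oc2cc(C)c(C(=O)OCc3ccccc3)c(O)c2)C(OC)(O[Si](C)(C)C)C=C(OC)C1 | intermediate (not isolated)
16 | benzyl 4-({2-[(2-heptyl-1,3-dithian-2-yl)methyl]-4-methoxy-6-oxocyclohexa-1,4-diene-1-carbonyl}oxy)-2-hydroxy-6-methylbenzoate | CCCCCCCC1(SCCCS1)CC1=C(C(=O)Oc2cc(C)c(C(=O)OCc3ccccc3)c(O)c2)C(=O)C=C(OC)C1 | intermediate (not isolated)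
17 | benzyl 4-({2-[(2-heptyl-1,3-dithian-2-yl)methyl]-6-hydroxy-4-methoxybenzoyl}oxy)-2-hydroxy-6-methylbenzoate | CCCCCCCC1(SCCCS1)Cc1cc(OC)cc(O)c1C(=O)Oc1cc(C)c(C(=O)OCc2ccccc2)c(O)c1 | intermediate
18 | benzyl 2-hydroxy-4-{[2-hydroxy-4-methoxy-6-(2-oxononyl)benzoyl]oxy}-6-methylbenzoate | CCCCCCCC(=O)Cc1cc(OC)cc(O)c1C(=O)Oc1cc(C)c(C(=O)OCc2ccccc2)c(O)c1 | intermediate
19 | 2-hydroxy-4-{[2-hydroxy-4-methoxy-6-(2-oxononyl)benzoyl]oxy}-6-methylbenzoic acid | CCCCCCCC(=O)Cc1cc(OC)cc(O)c1C(=O)Oc1cc(C)c(C(=O)O)c(O)c1 | target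

**Step count**

Total: 9 steps. Longest linear sequence: 7 steps (steps 1, 2, 3, 5, 7, 8, 9); steps 4 and 6 prepare the ring B phenol and the diene.

**Steps most likely to fail**

1. Step 7. The internal ynoate may react more slowly than the acyclic silyl ketene acetal diene decays thermally (silyl transfer, hydrolysis, unfavourable s-cis population), or the reaction may stop after conjugate addition without ring closure.
 Fallback, from 11 back to 17: a conformationally locked, thermally robust diene is used and aromatisation occurs by retro-Diels–Alder extrusion instead of elimination. 5,5-Dimethylcyclohexane-1,3-dione is silylated to 5,5-dimethyl-3-(trimethylsilyloxy)cyclohex-2-en-1-one F1 (Me3SiCl, Et3N), then enolised and silylated to 5,5-dimethyl-1,3-bis(trimethylsilyloxy)cyclohexa-1,3-diene F2 (LiN(i-Pr)2, Me3SiCl, THF, −78 °C). Heating 11 with F2 neat at 140 °C should give the bicyclo[2.2.2]octadiene adduct F3, which loses 2-methylprop-1-ene to give the ring A bis(trimethylsilyl) ether F4. Dilute HCl in THF should then give benzyl 4-({2-[(2-heptyl-1,3-dithian-2-yl)methyl]-4,6-dihydroxybenzoyl}oxy)-2-hydroxy-6-methylbenzoate F5. Its only non-chelated phenol (ring A C4–OH) is methylated with (trimethylsilyl)diazomethane in MeOH/toluene at 0 °C, which returns 17.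

2. Step 8. S-Methylation of the hindered 2,2-disubstituted dithiane may be slow, and prolonged warming could let the enol of the freed ketone attack the activated aryl ester, giving an isocoumarin and expelling ring B.
 Fallback, from 17 back to 18: activation of sulfur is separated from hydrolysis. Mono-S-oxidation with NaIO4 (1.05 equiv, MeOH/THF/H2O, 0 °C) should give the 1,3-dithiane 1-oxide F6 as a mixture of diastereomers. Brief acid-catalysed hydrolysis of this dithioacetal monoxide (catalytic HClO4, wet THF, 0 °C → rt) then releases ketone 18 and 1,2-dithiolane.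

3. Step 5. DMAP may cause prototropic isomerisation of the ynoate to the allenoate or add in conjugate fashion to the ynoate, and N-acylurea formation may compete.
 Fallback, from 8 back to 11: 8 is converted under neutral conditions into 4-(2-heptyl-1,3-dithian-2-yl)but-2-ynoyl chloride F7 with 1-chloro-N,N,2-trimethylprop-1-en-1-amine (CH2Cl2, 0 °C). F7 then acylates the free 4-OH of 10 in the presence of 2,6-lutidine (CH2Cl2, −20 °C), with no nucleophilic catalyst and no carbodiimide.

**Further compounds**

F1 | step 7 | 5,5-dimethyl-3-(trimethylsilyloxy)cyclohex-2-en-1-one | CC1(C)CC(=O)C=C(O[Si](C)(C)C)C1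
F2 | step 7 | 5,5-dimethyl-1,3-bis(trimethylsilyloxy)cyclohexa-1,3-diene | CC1(C)CC(O[Si](C)(C)C)=CC(O[Si](C)(C)C)=C1
F3 | step 7 | bicyclo[2.2.2]octa-2,5-diene Diels–Alder adduct of 11 and F2 (racemic; bridgehead OSiMe3 beside the ester-bearing carbon, CMe2–CH2 bridge) | CCCCCCCC1(SCCCS1)CC2=C(C(=O)Oc4cc(C)c(C(=O)OCc5ccccc5)c(O)c4)C3(O[Si](C)(C)C)C=C(O[Si](C)(C)C)C2C(C)(C)CC3
F4 | step 7 | benzyl 4-({2-[(2-heptyl-1,3-dithian-2-yl)methyl]-4,6-bis(trimethylsilyloxy)benzoyl}oxy)-2-hydroxy-6-methylbenzoate | CCCCCCCC1(SCCCS1)Cc1cc(O[Si](C)(C)C)cc(O[Si](C)(C)C)c1C(=O)Oc1cc(C)c(C(=O)OCc2ccccc2)c(O)c1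
F5 | step 7 | benzyl 4-({2-[(2-heptyl-1,3-dithian-2-yl)methyl]-4,6-dihydroxybenzoyl}oxy)-2-hydroxy-6-methylbenzoate | CCCCCCCC1(SCCCS1)Cc1cc(O)cc(O)c1C(=O)Oc1cc(C)c(C(=O)OCc2ccccc2)c(O)c1
F6 | step 8 | benzyl 4-({2-[(2-heptyl-1-oxido-1,3-dithian-2-yl)methyl]-6-hydroxy-4-methoxybenzoyl}oxy)-2-hydroxy-6-methylbenzoate (mixture of diastereomers) | CCCCCCCC1(SCCCS1=O)Cc1cc(OC)cc(O)c1C(=O)Oc1cc(C)c(C(=O)OCc2ccccc2)c(O)c1
F7 | step 5 | 4-(2-heptyl-1,3-dithian-2-yl)but-2-ynoyl chloride | CCCCCCCC1(SCCCS1)CC#CC(=O)Cl
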